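**Retrosynthetic overview**
- Target 17 comes from tetra-O-benzyl flavanonol 16 by hydrogenolysis of the four benzyl ethers.
- Feature: in ring C the ether oxygen O1 and the ketone carbon C4 sit on neighbouring ring-A carbons, C8a (next to the C8 benzyl carbon) and C4a (next to the C5 oxygen). This 1,2-oxygen/acyl pattern is read as an aryne C4a≡C8a that has taken up a carboxylate.
- Key disconnection (O1–C8a, C4–C4a and O1–C2 in one operation): aryne 13, released from silyl triflate 9, plus potassium (2R,3S)-glycidate 12. Ring C is the only ring formed; ring A, ring B and the benzyl arene are bought.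
- 9 comes from 3,5-bis(benzyloxy)phenol 1 by boron-tethered ortho-hydroxybenzylation with aldehyde 2, ionic reduction, ortho-bromination, O-silylation and retro-Brook shift/triflation.
- 12 comes from the same aldehyde 2 by Wittig olefination, chiral-dioxirane epoxidation and silanolate ester cleavage.

Key step: step 9

Remark on the chemistry: the epoxy acid partner is carried as its anhydrous potassium salt 12, because free 3-(4-alkoxyphenyl)glycidic acids decarboxylate readily and an acidic proton would quench the aryl anion before acyl transfer; phenol 1 is taken as a catalogue compound, and the epoxidation catalyst is the known ketone made by macrolactonisation of (R)-1,1'-binaphthyl-2,2'-dicarboxylic acid with 1,3-dihydroxyacetone.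

**Route**

Step 1
Reactants: 1 3,5-bis(benzyloxy)phenol; 2 4-(benzyloxy)benzaldehyde
Product: 3 5,7-bis(benzyloxy)-4-[4-(benzyloxy)phenyl]-2-phenyl-4H-1,3,2-benzodioxaborinine (racemic at C4)
Conditions: PhB(OH)2 (1.1 equiv), EtCO2H (cat.), toluene, reflux, Dean–Stark
Reagents that add atoms: phenylboronic acid, OB(O)c1ccccc1
Why: Nagata ortho-hydroxyalkylation, in which the aryloxyboronate delivers the aldehyde carbon through a six-membered transition state only to a carbon ortho to the phenol oxygen (C2 and C6 of 1 are equivalent), so attack at C4 between the two benzyloxy groups is excluded; the benzylic stereocentre forms racemic and is removed in step 2.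

Step 2
Reactants: 3 5,7-bis(benzyloxy)-4-[4-(benzyloxy)phenyl]-2-phenyl-4H-1,3,2-benzodioxaborinine
Product: 4 3,5-bis(benzyloxy)-2-[4-(benzyloxy)benzyl]phenol
Conditions: Et3SiH (3 equiv), TFA, CH2Cl2, −20 → 0 °C; aq. NaHCO3
Reagents that add atoms: none
Why: Ionic hydrogenation, in which acid ionises the doubly activated benzylic C–O bond to a diarylmethyl (o-quinone methide type) cation that the silane reduces, and work-up hydrolyses the aryl boronate to the free phenol while the aryl benzyl ethers survive the short cold acid exposure.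

Step 3
Reactants: 4 3,5-bis(benzyloxy)-2-[4-(benzyloxy)benzyl]phenol
Product: 5 3,5-bis(benzyloxy)-2-[4-(benzyloxy)benzyl]-6-bromophenol
Conditions: NBS (1.0 equiv), i-Pr2NH (10 mol %), CH2Cl2, −78 → 0 °C, dark
Reagents that add atoms: N-bromosuccinimide, O=C1CCC(=O)N1Br
Why: Amine-catalysed ortho-bromination of a phenol, in which the N-bromoamine hydrogen-bonded to the OH should deliver bromine to the only free ortho carbon (C6) in preference to C4, which lies para to the OH between two benzyloxy groups.

Step 4
Reactants: 5 3,5-bis(benzyloxy)-2-[4-(benzyloxy)benzyl]-6-bromophenol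
Product: 6 [3,5-bis(benzyloxy)-2-[4-(benzyloxy)benzyl]-6-bromophenoxy]trimethylsilane
Conditions: HMDS, THF, 70 °C; evaporation, used crude
Reagents that add atoms: hexamethyldisilazane, C[Si](C)(C)N[Si](C)(C)C
Why: Standard O-silylation of a phenol with HMDS, which gives only ammonia as by-product so that the moisture-sensitive silyl ether can be taken on after evaporation.

Step 5
Reactants: 6 [3,5-bis(benzyloxy)-2-[4-(benzyloxy)benzyl]-6-bromophenoxy]trimethylsilane
Product: 9 3,5-bis(benzyloxy)-2-[4-(benzyloxy)benzyl]-6-(trimethylsilyl)phenyl trifluoromethanesulfonate, via aryllithium 7 (not isolated), via lithium silylphenoxide 8 (not isolated)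
Conditions: n-BuLi (1.1 equiv), THF, −100 → −78 °C; then Tf2O, −100 °C → rt
Reagents that add atoms: trifluoromethanesulfonic anhydride, O=S(=O)(OS(=O)(=O)C(F)(F)F)C(F)(F)F; n-butyllithium, [Li]CCCC (lithium of 7 and 8 only)
Why: Bromine–lithium exchange outruns deprotonation of the benzylic positions at −100 °C, the ortho-lithio aryl silyl ether undergoes the 1,3 O→C silyl shift (retro-Brook rearrangement), and the lithium phenoxide is trapped by Tf2O, which is the standard entry to o-silylaryl triflates.

Step 6
Reactants: 2 4-(benzyloxy)benzaldehyde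
Product: 10 methyl (E)-3-[4-(benzyloxy)phenyl]prop-2-enoate
Conditions: Ph3P=CHCO2Me (1.1 equiv), toluene, 80 °C
Reagents that add atoms: methyl (triphenylphosphoranylidene)acetate, COC(=O)C=P(c1ccccc1)(c1ccccc1)c1ccccc1
Why: Wittig olefination with a stabilised ylide, which should give the E-cinnamate selectively from an aromatic aldehyde.

Step 7
Reactants: 10 methyl (E)-3-[4-(benzyloxy)phenyl]prop-2-enoate
Product: 11 methyl (2R,3S)-3-[4-(benzyloxy)phenyl]oxirane-2-carboxylate
Conditions: (R)-binaphthyl C2-symmetric ketone (Yang ketone, 10 mol %), Oxone, NaHCO3, 1,4-dioxane–aq. Na2EDTA, 25 °C; recrystallisation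
Reagents that add atoms: potassium peroxymonosulfate (Oxone), [K+].[O-]S(=O)(=O)OO
Why: Ketone-catalysed asymmetric epoxidation by a chiral dioxirane, a catalyst class established for electron-poor 4-alkoxycinnamates, in which concerted oxygen transfer keeps the trans geometry and the (R)-ketone (the enantiomer that gives (S,S)-stilbene oxide from trans-stilbene) should deliver oxygen to the Cα-re/Cβ-re face to set both centres as (2R,3S), the optical purity then being raised by recrystallisation of the ester.

Step 8
Reactants: 11 methyl (2R,3S)-3-[4-(benzyloxy)phenyl]oxirane-2-carboxylate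
Product: 12 potassium (2R,3S)-3-[4-(benzyloxy)phenyl]oxirane-2-carboxylate
Conditions: KOSiMe3 (1.0 equiv), THF, 0 °C → rt; filtration, drying in vacuo
Reagents that add atoms: potassium trimethylsilanolate, C[Si](C)(C)[O-].[K+]
Why: Anhydrous ester cleavage with potassium trimethylsilanolate, which should precipitate the potassium carboxylate directly without passing through the labile free glycidic acid and without touching the epoxide or either stereocentre.

Step 9
Reactants: 9 3,5-bis(benzyloxy)-2-[4-(benzyloxy)benzyl]-6-(trimethylsilyl)phenyl trifluoromethanesulfonate; 12 potassium (2R,3S)-3-[4-(benzyloxy)phenyl]oxirane-2-carboxylate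
Product: 16 (2R,3R)-5,7-bis(benzyloxy)-8-[4-(benzyloxy)benzyl]-2-[4-(benzyloxy)phenyl]-3-hydroxychroman-4-one, via aryne 13 (not isolated), via aryl carbanion ester 14 (not isolated), via acyl phenoxide 15 (not isolated)
Conditions: 12 (1.5 equiv), KF (3 equiv), 18-crown-6 (3 equiv), THF, 25 → 40 °C, Ar, slow addition of 9; then sat. aq. NH4Cl
Reagents that add atoms: none
Why: Proposed new method: fluoride attack on silicon expels triflate to give aryne 13, whose C8a (distal to the C5 benzyloxy group) takes the glycidate oxygen so that charge develops at C4a next to the inductively stabilising OBn; carbanion 14 then adds to its own ester carbonyl through a four-membered transition state and collapses with C–O cleavage to o-acyl phenoxide 15 (anionic Fries-type 1,3-acyl shift), and this phenoxide opens the epoxide to close ring C. The closest known reaction is the fluoride-mediated insertion of arynes into the C–O bond of carboxylic acids, which gives o-hydroxyaryl ketones and, with α,β-unsaturated acids, chroman-4-ones by a terminating oxa-Michael closure; here an epoxide takes the place of the enoate as the terminating electrophile. Ring C closes by 6-endo-tet epoxide opening (phenoxide O1 onto the benzylic carbon), the mode known from the cyclisation of 2'-hydroxychalcone epoxides to trans-dihydroflavonols, favoured over 5-exo attack at the α-carbon because the 4-benzyloxyphenyl group activates the benzylic C–O bond. C3 is carried over unchanged from C2 of the glycidate, and the new C2 stereocentre is set by SN2 inversion at the (3S) benzylic epoxide carbon, so the enantiopure trans-epoxide should give the 2,3-trans (2R,3R) product. The step needs carboxylate addition at C8a against the bulk of the C8 benzyl group, which the C5 alkoxy polarisation of the aryne should secure, and acyl transfer faster than protonation of 14, which the pre-formed anhydrous salt in THF and slow addition of 9 to excess 12 should secure while also limiting arylation of the product alkoxide by a second aryne.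

Step 10
Reactants: 16 (2R,3R)-5,7-bis(benzyloxy)-8-[4-(benzyloxy)benzyl]-2-[4-(benzyloxy)phenyl]-3-hydroxychroman-4-one
Product: 17 (2R,3R)-3,5,7-trihydroxy-8-(4-hydroxybenzyl)-2-(4-hydroxyphenyl)chroman-4-one
Conditions: H2 (1 atm), Pd(OH)2/C, EtOAc–MeOH, rt
Reagents that add atoms: none
Why: Catalytic hydrogenolysis of aryl benzyl ethers, under which the hydrogen-bonded C4 ketone and the C2–O1 bond of benzyl-protected dihydroflavonols are normally retained at 1 atm and neutral pH, and which touches neither stereocentre.

**Compound list**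

1 | 3,5-bis(benzyloxy)phenol | Oc1cc(OCc2ccccc2)cc(OCc2ccccc2)c1 | starting material
2 | 4-(benzyloxy)benzaldehyde | O=Cc1ccc(OCc2ccccc2)cc1 | starting material
3 | 5,7-bis(benzyloxy)-4-[4-(benzyloxy)phenyl]-2-phenyl-4H-1,3,2-benzodioxaborinine (racemic) | B1(c2ccccc2)Oc2cc(OCc3ccccc3)cc(OCc3ccccc3)c2C(c2ccc(OCc3ccccc3)cc2)O1 | intermediate
4 | 3,5-bis(benzyloxy)-2-[4-(benzyloxy)benzyl]phenol | Oc1cc(OCc2ccccc2)cc(OCc2ccccc2)c1Cc1ccc(OCc2ccccc2)cc1 | intermediate
5 | 3,5-bis(benzyloxy)-2-[4-(benzyloxy)benzyl]-6-bromophenol | Oc1c(Br)c(OCc2ccccc2)cc(OCc2ccccc2)c1Cc1ccc(OCc2ccccc2)cc1 | intermediate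
6 | [3,5-bis(benzyloxy)-2-[4-(benzyloxy)benzyl]-6-bromophenoxy]trimethylsilane | C[Si](C)(C)Oc1c(Br)c(OCc2ccccc2)cc(OCc2ccccc2)c1Cc1ccc(OCc2ccccc2)cc1 | intermediate
7 | {4,6-bis(benzyloxy)-3-[4-(benzyloxy)benzyl]-2-(trimethylsilyloxy)phenyl}lithium | C[Si](C)(C)Oc1c([Li])c(OCc2ccccc2)cc(OCc2ccccc2)c1Cc1ccc(OCc2ccccc2)cc1 | intermediate (not isolated)
8 | lithium 3,5-bis(benzyloxy)-2-[4-(benzyloxy)benzyl]-6-(trimethylsilyl)phenoxide | [Li+].[O-]c1c([Si](C)(C)C)c(OCc2ccccc2)cc(OCc2ccccc2)c1Cc1ccc(OCc2ccccc2)cc1 | intermediate (not isolated)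
9 | 3,5-bis(benzyloxy)-2-[4-(benzyloxy)benzyl]-6-(trimethylsilyl)phenyl trifluoromethanesulfonate (TMS on the future C4a, OTf on the future C8a) | C[Si](C)(C)c1c(OCc2ccccc2)cc(OCc2ccccc2)c(Cc2ccc(OCc3ccccc3)cc2)c1OS(=O)(=O)C(F)(F)F | intermediate
10 | methyl (E)-3-[4-(benzyloxy)phenyl]prop-2-enoate | COC(=O)/C=C/c1ccc(OCc2ccccc2)cc1 | intermediate
11 | methyl (2R,3S)-3-[4-(benzyloxy)phenyl]oxirane-2-carboxylate (trans) | O1[C@@H](c2ccc(OCc3ccccc3)cc2)[C@@H]1C(=O)OC | intermediate
12 | potassium (2R,3S)-3-[4-(benzyloxy)phenyl]oxirane-2-carboxylate | O1[C@@H](c2ccc(OCc3ccccc3)cc2)[C@@H]1C(=O)[O-].[K+] | intermediate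
13 | 3,5-bis(benzyloxy)-6-[4-(benzyloxy)benzyl]-1,2-didehydrobenzene (aryne) | C1(OCc2ccccc2)=CC(OCc2ccccc2)=C(Cc2ccc(OCc3ccccc3)cc2)C#C1 | intermediate (not isolated)
14 | potassium salt of the 4,6-bis(benzyloxy)-3-[4-(benzyloxy)benzyl]-2-{[(2R,3S)-3-(4-benzyloxyphenyl)oxirane-2-carbonyl]oxy}phenyl anion | O1[C@@H](c2ccc(OCc3ccccc3)cc2)[C@@H]1C(=O)Oc1[c-]c(OCc2ccccc2)cc(OCc2ccccc2)c1Cc1ccc(OCc2ccccc2)cc1.[K+] | intermediate (not isolated)
15 | potassium 3,5-bis(benzyloxy)-6-[4-(benzyloxy)benzyl]-2-{[(2R,3S)-3-(4-benzyloxyphenyl)oxiran-2-yl]carbonyl}phenoxide | O1[C@@H](c2ccc(OCc3ccccc3)cc2)[C@@H]1C(=O)c1c([O-])c(Cc2ccc(OCc3ccccc3)cc2)c(OCc2ccccc2)cc1OCc1ccccc1.[K+] | intermediate (not isolated)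
16 | (2R,3R)-5,7-bis(benzyloxy)-8-[4-(benzyloxy)benzyl]-2-[4-(benzyloxy)phenyl]-3-hydroxychroman-4-one (2,3-trans) | O=C1c2c(OCc3ccccc3)cc(OCc3ccccc3)c(Cc3ccc(OCc4ccccc4)cc3)c2O[C@H](c2ccc(OCc3ccccc3)cc2)[C@H]1O | intermediate
17 | (2R,3R)-3,5,7-trihydroxy-8-(4-hydroxybenzyl)-2-(4-hydroxyphenyl)chroman-4-one | O=C1c2c(O)cc(O)c(Cc3ccc(O)cc3)c2O[C@H](c2ccc(O)cc2)[C@H]1O | target

**Step count**

Total step count: 10. Longest linear sequence: 7 steps (1 → 3 → 4 → 5 → 6 → 9 → 16 → 17; steps 1–5, 9, 10). The glycidate arm (steps 6–8) joins at step 9.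

**Steps most likely to fail**

1. The aryne cascade (step 9, the proposed new method). Several processes could defeat it:
   - carboxylate addition at C4a instead of C8a, if the C8 benzyl group steers the nucleophile;
   - protonation of the aryl anion before acyl transfer;
   - capture of the aryne by the electron-rich arene of its own C8 benzyl group;
   - epoxide opening at the α-carbon (5-exo) or with ionisation at the benzylic carbon;
   - base-induced ring contraction or air oxidation of the product alkoxide.

   The fallback uses only known chemistry and no aryne; it sets out from bromophenol 5 and aldehyde 2 and returns at 16. Phenol 5 is protected with chloromethyl methyl ether and NaH to give 1,5-bis(benzyloxy)-4-[4-(benzyloxy)benzyl]-2-bromo-3-(methoxymethoxy)benzene F1. Bromine–lithium exchange (n-BuLi, THF, −78 °C) and acylation with N-methoxy-N-methylacetamide give the 2'-MOM-protected acetophenone F2. Claisen–Schmidt condensation with 2 (KOH, EtOH) gives the 2'-MOM-protected chalcone F3. Juliá–Colonna epoxidation (poly-L-leucine, urea–H2O2, DBU, THF) should give the (2R,3S)-epoxy ketone F4. HCl in MeOH then removes the MOM group, and the freed phenol opens the epoxide at the benzylic carbon with inversion, the classical closure to trans-dihydroflavonols, giving 16.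

2. The ortho-bromination (step 3). Bromine may enter para to the hydroxyl (C4, between the benzyloxy groups) or twice, and the isomers may be hard to separate. The fallback changes where the regiocontrol comes from; it sets out from 1 and returns at 5. Phenol 1, in which both ortho carbons are equivalent and the only competing monobromide is the symmetric 4-bromo isomer, is brominated first (NBS, i-Pr2NH cat., CH2Cl2, −78 °C) to give 3,5-bis(benzyloxy)-2-bromophenol F5. The boron-tethered condensation with 2 and PhB(OH)2 can then reach only the remaining ortho carbon and gives the 8-bromo dioxaborin F6. Et3SiH/TFA reduction as in step 2 gives 5.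

3. The asymmetric epoxidation (step 7). Facial selectivity may be incomplete and not corrected by recrystallisation, and the electron-poor alkene may be oxidised too slowly, so that the ketone catalyst decomposes. The fallback replaces catalyst control by resolution; it sets out from 2 and returns at 11. Darzens condensation of 2 with methyl chloroacetate (NaOMe, MeOH, −10 °C) gives the racemic trans-glycidate F7. Lipase-catalysed enantioselective hydrolysis (Serratia marcescens lipase, toluene–aqueous buffer), the resolution used for the 4-methoxy analogue, should consume the (2S,3R)-ester and leave 11.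

**Further compounds**

F1 | step 9 | 1,5-bis(benzyloxy)-4-[4-(benzyloxy)benzyl]-2-bromo-3-(methoxymethoxy)benzene | COCOc1c(Br)c(OCc2ccccc2)cc(OCc2ccccc2)c1Cc1ccc(OCc2ccccc2)cc1
F2 | step 9 | 1-{4,6-bis(benzyloxy)-3-[4-(benzyloxy)benzyl]-2-(methoxymethoxy)phenyl}ethan-1-one | CC(=O)c1c(OCOC)c(Cc2ccc(OCc3ccccc3)cc2)c(OCc2ccccc2)cc1OCc1ccccc1
F3 | step 9 | (E)-1-{4,6-bis(benzyloxy)-3-[4-(benzyloxy)benzyl]-2-(methoxymethoxy)phenyl}-3-[4-(benzyloxy)phenyl]prop-2-en-1-one | O=C(/C=C/c1ccc(OCc2ccccc2)cc1)c1c(OCOC)c(Cc2ccc(OCc3ccccc3)cc2)c(OCc2ccccc2)cc1OCc1ccccc1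
F4 | step 9 | {4,6-bis(benzyloxy)-3-[4-(benzyloxy)benzyl]-2-(methoxymethoxy)phenyl}{(2R,3S)-3-[4-(benzyloxy)phenyl]oxiran-2-yl}methanone | O1[C@@H](c2ccc(OCc3ccccc3)cc2)[C@@H]1C(=O)c1c(OCOC)c(Cc2ccc(OCc3ccccc3)cc2)c(OCc2ccccc2)cc1OCc1ccccc1
F5 | step 3 | 3,5-bis(benzyloxy)-2-bromophenol | Oc1cc(OCc2ccccc2)cc(OCc2ccccc2)c1Br
F6 | step 3 | 5,7-bis(benzyloxy)-4-[4-(benzyloxy)phenyl]-8-bromo-2-phenyl-4H-1,3,2-benzodioxaborinine (racemic) | B1(c2ccccc2)Oc2c(Br)c(OCc3ccccc3)cc(OCc3ccccc3)c2C(c2ccc(OCc3ccccc3)cc2)O1
F7 | step 7 | methyl trans-3-[4-(benzyloxy)phenyl]oxirane-2-carboxylate, racemic (both enantiomers written) | O1[C@@H](c2ccc(OCc3ccccc3)cc2)[C@@H]1C(=O)OC.O1[C@H](c2ccc(OCc3ccccc3)cc2)[C@H]1C(=O)OC
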